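Count the catalyst as a charge that wears out, not as a rate. These are the minutes of a short meeting on the flask below; the runs and questions were tabled first.

common to all: starting material 0.50 M
- red: second substrate 0.50 M; reagent 0.55 M; capture agent 0.025 M; free catalyst 5 mM; temperature 25 °C; the very flask that is asked about, followed so far
- grey: second substrate 1 M; reagent 0.55 M; capture agent 0.025 M; free catalyst 5 mM; temperature 31 °C; run made earlier
- flask: second substrate 0.500 M; reagent 0.550 M; capture agent 0.0250 M; free catalyst 5.0 mM; temperature 25 °C; time 8.0 min

| run | time / min | target / % | starting material / % |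
|---|---|---|---|
| red | 0.333 | 6.0 | 94.5 |
| red | 1.00 | 14.4 | 85.1 |
| red | 1.50 | 17.0 | 83.0 |
| red | 2.50 | 18.1 | 80.5 |
| red | 4.00 | 20.7 | 77.2 |
| red | 5.00 | 23.2 | 75.5 |
| grey | 0.500 | 8.3 | 89.5 |
| grey | 1.00 | 14.7 | 82.3 |
| grey | 1.33 | 15.9 | 83.9 |
| grey | 2.00 | 17.0 | 80.3 |
| grey | 2.50 | 18.4 | 79.7 |
| grey | 3.00 | 22.1 | 79.8 |

(each reading ± 1 percentage point)

- maple: change nothing and wait 15 min more
- larch: at 8.0 min raise the temperature by 25 K, then wait 15 min
- ash: at 8.0 min add free catalyst, 100 % of the amount charged, then wait 15 min
- oak: at 8.0 min add reagent, 100 % of the amount charged, then wait 15 min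

- target is meant together with its idle complex
- what is added takes up no volume worth counting
- reactions considered so far: second substrate + free catalyst <-> catalyst intermediate B; catalyst intermediate A + capture agent -> trapped intermediate; reagent + catalyst intermediate A <-> free catalyst + target; reagent + catalyst intermediate B -> free catalyst + second product; free catalyst + target <-> idle complex; starting material + free catalyst <-> catalyst intermediate A

- target, in percent of the starting material first charged, at 8.0 min
- the option that brings most further target ("none" if no option brings more than 2 percentage points) (maple / larch / ash / oak / none)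
- target present, in percent of the starting material first charged, after maple
- target present, in percent of the starting material first charged, after oak

I opened with the red run: target rose to 17.0 % by 1.50 min, then crept to 23.2 % by 5.00 min. The grey run, hotter and with more second substrate, bent in the same way and read 22.1 % at 3.00 min.

I proposed the symmetric case as the zero of the scale. Suppose catalyst intermediate A takes reagent and capture agent with equal ease, a selectivity factor of one. Then [reagent]/[capture agent] gives odds of 22.0 to one that it goes on rather than being trapped. A trapped catalyst stops working, and more capture agent is charged than catalyst. So the odds times [free catalyst] charged, over [starting material] charged, give 22.0 %. I called this the turnover allowance: the target, as a percentage of the starting material charged, that a catalyst charge yields before trapping ends it, on the supposition of equal ease and with [reagent] and [capture agent] held at the values used for the odds.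

The last red reading stands 1.2 percentage points above it, about one standard deviation of the scatter. As my own reckoning I committed to about 22.0 % at 8.0 min, to about the same after maple or oak, and to ash as best: on this reckoning, fresh catalyst brings a fresh allowance.

The forecast read the tail as live, holding that “Capture agent can only kill catalyst, not explain a steady tail”. It gave 28.5 % now, 50 % after maple, 60 % after oak, and ash as best. We agreed on the option and parted on the waiting.

The flask gives 22.0 % at 8.0 min, 22.1 % after maple and 22.2 % after oak. The best option is ash, which gains 13 points.

    second substrate + free catalyst ⇌ catalyst intermediate B (K = 3.40 M⁻¹, k = 4.54 M⁻¹ s⁻¹, Ea = 39.0 kJ mol⁻¹, ΔH = −29.0 kJ mol⁻¹)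
    catalyst intermediate A + capture agent → trapped intermediate (k = 3.36 M⁻¹ s⁻¹, Ea = 41.0 kJ mol⁻¹)
    reagent + catalyst intermediate A ⇌ free catalyst + target (K = 2.10, k = 4.75 M⁻¹ s⁻¹, Ea = 58.0 kJ mol⁻¹, ΔH = −41.0 kJ mol⁻¹)
    reagent + catalyst intermediate B → free catalyst + second product (k = 1.48 M⁻¹ s⁻¹, Ea = 54.0 kJ mol⁻¹)
    free catalyst + target ⇌ idle complex, settled at all times (K = 1.60 M⁻¹, ΔH = 27.0 kJ mol⁻¹)
    starting material + free catalyst ⇌ catalyst intermediate A (K = 10.4 M⁻¹, k = 1.68 M⁻¹ s⁻¹, Ea = 60.0 kJ mol⁻¹, ΔH = −25.0 kJ mol⁻¹)
    (constants at 25 °C)

Removing the trapping step lifts this flask's target at 8.0 min from 22.0 % to 52.8 %, the largest single effect tried. At 8.0 min the flask's remaining reagent and capture agent give odds of 16.5, so the added catalyst has an allowance of 16.5 % against the 13 points gained. The neighbouring flask charged with 2.2 M of reagent has an allowance of 88.0 %; at 8.0 min it holds 58.2 % target, with 91.9 % of its catalyst trapped.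

The runs stem from a simulated flask from invented constants; the scatter is artificial.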